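Everything rests on cutting the methyl-bearing naphthalene ring (C1'–C4') at C1'–C8a' and C4'–C4a'. Because C4a' lies next to the C5' methoxy group, the C4a'–C8a' fusion bond can be the strained bond of a 3-methoxybenzyne; the lithium dienolate of N,N-diethyl-3-methylbut-2-enamide then forms both bonds, closes the ring and sets the C4' oxygen and the C2' methyl group in one operation. The precursor is an unhindered biaryl: the cis-(1R,3S) N-methyl tetrahydroisoquinoline with a 3-chloro-4-methoxyphenyl group on C5, made by an easy Suzuki coupling. The crowded C5–C8' axis thus arises only after its bond exists, and N-methyl is carried throughout, so one O-methylation ends the route.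

Key step: step 9

Assumption: the target SMILES leaves the C5–C8' axis undefined, so the route aims at the (1R,3S) compound without control of the axis, and atropo-diastereomers formed in step 9 would be separated by chromatography if wanted; primed locants refer to the naphthalene, unprimed ones to the isoquinoline.

Step 1
Reactants: 1 tert-butyl N-[(2S)-1-hydroxypropan-2-yl]carbamate (N-Boc-L-alaninol)
Product: 3 tert-butyl (2S)-2-methylaziridine-1-carboxylate, via primary tosylate 2 (not isolated)
Conditions: TsCl, powdered KOH, Et2O, reflux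
Reagents that add atoms: none
Why: Tosylation of the primary alcohol and base-induced intramolecular N-alkylation of the carbamate anion (3-exo-tet aziridine closure) take place at the CH2 carbon, so the S stereocentre from L-alaninol is not touched.

Step 2
Reactants: 4 1-bromo-3,5-dimethoxybenzene; 3 tert-butyl (2S)-2-methylaziridine-1-carboxylate
Product: 6 tert-butyl N-[(2S)-1-(3,5-dimethoxyphenyl)propan-2-yl]carbamate, via aryl Grignard reagent 5 (not isolated)
Conditions: Mg, THF, reflux; then 3, CuBr·SMe2 (10 mol %), THF, −30 → 0 °C; aq work-up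
Reagents that add atoms: none
Why: Copper-catalysed SN2 ring opening of the carbamate-activated aziridine by the aryl Grignard reagent occurs at the unsubstituted CH2 carbon, so the C–N stereocentre keeps its S configuration.

Step 3
Reactants: 6 tert-butyl N-[(2S)-1-(3,5-dimethoxyphenyl)propan-2-yl]carbamate
Product: 8 N-[(2S)-1-(3,5-dimethoxyphenyl)propan-2-yl]acetamide, via amine hydrochloride 7 (not isolated)
Conditions: 4 M HCl in dioxane, rt; evaporate; Ac2O, Et3N, CH2Cl2, 0 °C → rt
Reagents that add atoms: acetic anhydride, CC(=O)OC(C)=O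
Why: Acidolysis of the Boc group followed by N-acylation of the amine salt with acetic anhydride (protecting-group exchange to the amide needed for cyclodehydration) does not involve the stereocentre.

Step 4
Reactants: 8 N-[(2S)-1-(3,5-dimethoxyphenyl)propan-2-yl]acetamide
Product: 9 (3S)-6,8-dimethoxy-1,3-dimethyl-3,4-dihydroisoquinoline
Conditions: POCl3, MeCN, reflux; basic aq work-up
Reagents that add atoms: none
Why: Bischler–Napieralski cyclodehydration: the nitrilium ion attacks a ring carbon ortho to one methoxy group and para to the other, and since the two ortho positions of the side chain are equivalent only the 6,8-dimethoxy isomer can form.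

Step 5
Reactants: 9 (3S)-6,8-dimethoxy-1,3-dimethyl-3,4-dihydroisoquinoline
Product: 11 (1R,3S)-6,8-dimethoxy-1,2,3-trimethyl-1,2,3,4-tetrahydroisoquinoline, via cis secondary amine 10 (not isolated)
Conditions: NaBH4, MeOH, −20 → 0 °C; then 37% aq HCHO, rt; NaBH4, 0 °C → rt
Reagents that add atoms: formaldehyde, C=O
Why: Borohydride reduction of the cyclic imine delivers hydride axially to C1 of the half-chair in which the C3 methyl group is pseudo-equatorial, which sets C1 as R and gives the 1,3-cis amine, and reductive amination with formaldehyde then methylates nitrogen without touching either stereocentre.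

Step 6
Reactants: 11 (1R,3S)-6,8-dimethoxy-1,2,3-trimethyl-1,2,3,4-tetrahydroisoquinoline
Product: 12 (1R,3S)-5-iodo-6,8-dimethoxy-1,2,3-trimethyl-1,2,3,4-tetrahydroisoquinoline
Conditions: NIS (1.05 equiv), CF3CO2H (3 equiv), MeCN, 0 °C → rt
Reagents that add atoms: N-iodosuccinimide, O=C1CCC(=O)N1I
Why: Electrophilic aromatic iodination goes to C5, para to the C8 methoxy and ortho to the C6 methoxy group, in preference to C7 between the two methoxy groups, while CF3CO2H activates NIS and keeps the amine protonated and thus safe from oxidation.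

Step 7
Reactants: 12 (1R,3S)-5-iodo-6,8-dimethoxy-1,2,3-trimethyl-1,2,3,4-tetrahydroisoquinoline; 13 (3-chloro-4-methoxyphenyl)boronic acid
Product: 14 (1R,3S)-5-(3-chloro-4-methoxyphenyl)-6,8-dimethoxy-1,2,3-trimethyl-1,2,3,4-tetrahydroisoquinoline
Conditions: Pd(PPh3)4 (5 mol %), 2 M aq Na2CO3, DME, 85 °C
Reagents that add atoms: none
Why: Suzuki–Miyaura coupling with a boronic acid that has no ortho substituent is sterically easy, and zerovalent palladium with PPh3 inserts into the C–I bond but not into the electron-rich aryl chloride, which is kept for step 9.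

Step 8
Reactants: 15 3-methylbut-2-enoyl chloride; 16 diethylamine
Product: 17 N,N-diethyl-3-methylbut-2-enamide
Conditions: Et2NH (2.2 equiv), CH2Cl2, 0 °C → rt
Reagents that add atoms: none
Why: Acylation of a secondary amine by an acid chloride (amide formation), the second equivalent of amine taking up HCl.

Step 9
Reactants: 14 (1R,3S)-5-(3-chloro-4-methoxyphenyl)-6,8-dimethoxy-1,2,3-trimethyl-1,2,3,4-tetrahydroisoquinoline; 17 N,N-diethyl-3-methylbut-2-enamide
Product: 20 5-[(1R,3S)-6,8-dimethoxy-1,2,3-trimethyl-1,2,3,4-tetrahydroisoquinolin-5-yl]-8-methoxy-3-methylnaphthalen-1-ol, via lithium dienolate 18 (not isolated), via aryne 19 (not isolated)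
Conditions: LDA (5 equiv), 17 (3 equiv), THF, −78 °C; then 14, −78 °C → rt; H2O
Reagents that add atoms: none
Why: Lithium diisopropylamide converts 17 into the gamma-deprotonated dienolate 18 and, on warming, removes C8a'–H of 14, the only hydrogen flanking chlorine, so that loss of LiCl gives the single aryne 19 with its strained bond at C4a'–C8a'. The gamma-carbon of 18 adds to C8a' (C1'–C8a' bond), the aryllithium left at C4a' adds to the amide carbonyl (C4'–C4a' bond) with expulsion of lithium diethylamide, and the cyclohexadienone so formed tautomerises to the naphtholate. The closest known reaction type is the annulation of 3-methoxybenzynes, generated from 2-haloanisoles by lithium amides, with this same lithiated amide to give 8-methoxy-3-methyl-1-naphthols, here applied to a haloanisole that carries an aryl group. The ring C1'–C2'–C3'–C4'–C4a'–C8a' closes in the 6-exo-trig mode, the aryl anion attacking a carbonyl group whose oxygen stays outside the new ring. No stereocentre is created, and the C5–C8' axis, which becomes hindered only now, is expected as a mixture of atropo-diastereomers. The step needs carbon–carbon bond formation at C8a' and not at C4a', which the sigma-withdrawing C5' methoxy group secures by polarising the aryne toward attack at the remote carbon with the carbanion developing beside oxygen, while the isoquinoline ring twisted out of the aryne plane leaves the in-plane approach open and the N-methyl amine offers the bases no carbonyl group or acidified C–H.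

Step 10
Reactants: 20 5-[(1R,3S)-6,8-dimethoxy-1,2,3-trimethyl-1,2,3,4-tetrahydroisoquinolin-5-yl]-8-methoxy-3-methylnaphthalen-1-ol
Product: 21 (1R,3S)-5-(4,5-dimethoxy-7-methylnaphthalen-1-yl)-6,8-dimethoxy-1,2,3-trimethyl-1,2,3,4-tetrahydroisoquinoline
Conditions: PhNMe3Cl (1.5 equiv), K2CO3, DMF, 100 °C
Reagents that add atoms: trimethylphenylammonium chloride, C[N+](C)(C)c1ccccc1.[Cl-]
Why: O-Methylation of the naphtholate by SN2 methyl transfer from the trimethylanilinium ion (Williamson-type ether synthesis), a reagent that methylates phenoxides but leaves tertiary amines unquaternised, as in the conversion of phenolic N-methyl alkaloids into their methyl ethers.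

Compound list
1 | tert-butyl N-[(2S)-1-hydroxypropan-2-yl]carbamate (N-Boc-L-alaninol) | C[C@H](NC(=O)OC(C)(C)C)CO | starting material
2 | (2S)-2-[(tert-butoxycarbonyl)amino]propyl 4-methylbenzenesulfonate | C[C@H](NC(=O)OC(C)(C)C)COS(=O)(=O)c1ccc(C)cc1 | intermediate
3 | tert-butyl (2S)-2-methylaziridine-1-carboxylate | C[C@H]1CN1C(=O)OC(C)(C)C | intermediate
4 | 1-bromo-3,5-dimethoxybenzene | COc1cc(Br)cc(OC)c1 | starting material
5 | (3,5-dimethoxyphenyl)magnesium bromide | COc1cc([Mg]Br)cc(OC)c1 | intermediate
6 | tert-butyl N-[(2S)-1-(3,5-dimethoxyphenyl)propan-2-yl]carbamate | C[C@H](NC(=O)OC(C)(C)C)Cc1cc(OC)cc(OC)c1 | intermediate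
7 | (2S)-1-(3,5-dimethoxyphenyl)propan-2-aminium chloride | C[C@H]([NH3+])Cc1cc(OC)cc(OC)c1.[Cl-] | intermediate
8 | N-[(2S)-1-(3,5-dimethoxyphenyl)propan-2-yl]acetamide | C[C@H](NC(C)=O)Cc1cc(OC)cc(OC)c1 | intermediate
9 | (3S)-6,8-dimethoxy-1,3-dimethyl-3,4-dihydroisoquinoline | COc1cc(OC)c2c(c1)C[C@H](C)N=C2C | intermediate
10 | (1R,3S)-6,8-dimethoxy-1,3-dimethyl-1,2,3,4-tetrahydroisoquinoline | COc1cc(OC)c2c(c1)C[C@H](C)N[C@@H]2C | intermediate
11 | (1R,3S)-6,8-dimethoxy-1,2,3-trimethyl-1,2,3,4-tetrahydroisoquinoline | COc1cc(OC)c2c(c1)C[C@H](C)N(C)[C@@H]2C | intermediate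
12 | (1R,3S)-5-iodo-6,8-dimethoxy-1,2,3-trimethyl-1,2,3,4-tetrahydroisoquinoline | COc1cc(OC)c2c(c1I)C[C@H](C)N(C)[C@@H]2C | intermediate
13 | (3-chloro-4-methoxyphenyl)boronic acid | COc1ccc(B(O)O)cc1Cl | starting material
14 | (1R,3S)-5-(3-chloro-4-methoxyphenyl)-6,8-dimethoxy-1,2,3-trimethyl-1,2,3,4-tetrahydroisoquinoline | COc1cc(OC)c2c(c1-c1ccc(OC)c(Cl)c1)C[C@H](C)N(C)[C@@H]2C | intermediate
15 | 3-methylbut-2-enoyl chloride | CC(C)=CC(=O)Cl | starting material
16 | diethylamine | CCNCC | starting material
17 | N,N-diethyl-3-methylbut-2-enamide | CCN(CC)C(=O)C=C(C)C | intermediate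
18 | lithium 1-(diethylamino)-3-methylbuta-1,3-dien-1-olate | C=C(C)C=C(O[Li])N(CC)CC | intermediate
19 | (1R,3S)-5-(2,3-didehydro-4-methoxyphenyl)-6,8-dimethoxy-1,2,3-trimethyl-1,2,3,4-tetrahydroisoquinoline (aryne) | COc1cc(OC)c2c(c1C1=CC=C(OC)C#C1)C[C@H](C)N(C)[C@@H]2C | intermediate
20 | 5-[(1R,3S)-6,8-dimethoxy-1,2,3-trimethyl-1,2,3,4-tetrahydroisoquinolin-5-yl]-8-methoxy-3-methylnaphthalen-1-ol | COc1cc(OC)c2c(c1-c1ccc(OC)c3c(O)cc(C)cc13)C[C@H](C)N(C)[C@@H]2C | intermediate
21 | (1R,3S)-5-(4,5-dimethoxy-7-methylnaphthalen-1-yl)-6,8-dimethoxy-1,2,3-trimethyl-1,2,3,4-tetrahydroisoquinoline | COc1cc(OC)c2c(c1-c1ccc(OC)c3c(OC)cc(C)cc13)C[C@H](C)N(C)[C@@H]2C | target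

Total step count: 10. Longest linear sequence: 9 steps (steps 1 to 7, 9 and 10, from 1 to 21); step 8 is a one-step side branch.

Steps most likely to fail

Step 9. The dienolate may add at C4a' instead of C8a', the base may be slow to reach the flanked C8a'–H, or the crowded aryne may be captured by the amide bases before the dienolate arrives. The fallback finishes the naphthalene before the biaryl bond is made; it sets out from amide 17 and iodide 12 and comes back at target 21. The same LDA annulation, run with 17 on commercial 2-chloroanisole (the parent case of this reaction), should give 8-methoxy-3-methylnaphthalen-1-ol F1. Acetylation (Ac2O, pyridine) gives 8-methoxy-3-methylnaphthalen-1-yl acetate F2, whose acetoxy-bearing ring is deactivated. NBS in MeCN should therefore brominate para to the methoxy group and give 5-bromo-8-methoxy-3-methylnaphthalen-1-yl acetate F3. Methanolysis (K2CO3, MeOH) to 5-bromo-8-methoxy-3-methylnaphthalen-1-ol F4 and O-methylation (MeI, K2CO3, acetone) give 1-bromo-4,5-dimethoxy-7-methylnaphthalene F5. Bromine–lithium exchange (n-BuLi, THF, −78 °C), B(OMe)3 and acidic work-up give (4,5-dimethoxy-7-methylnaphthalen-1-yl)boronic acid F6. A hindered Suzuki–Miyaura coupling of F6 with 12 (Pd(PPh3)4, K3PO4, DMF, 100 °C), of the kind established for 5,8'-linked naphthylisoquinolines, then gives 21 directly.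

Step 6. Iodination may spill over to C7 or to a second position, or the electrophilic iodine source may oxidise the benzylic tertiary amine to an iminium ion. The fallback places iodine before the heterocycle and the amine exist; it sets out from acetamide 8 and comes back at iodide 12. NIS with catalytic CF3CO2H in MeCN should iodinate the ring of 8 ortho to the side chain (para to one methoxy group) to give N-[(2S)-1-(2-iodo-3,5-dimethoxyphenyl)propan-2-yl]acetamide F7. Bischler–Napieralski cyclisation (POCl3, MeCN, reflux) can then occur only at the one free ortho position and gives (3S)-5-iodo-6,8-dimethoxy-1,3-dimethyl-3,4-dihydroisoquinoline F8. NaBH4 reduction to cis-(1R,3S)-5-iodo-6,8-dimethoxy-1,3-dimethyl-1,2,3,4-tetrahydroisoquinoline F9 and reductive methylation (aq HCHO, NaBH4), as in step 5, give 12.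

Step 10. Methyl transfer to the hydrogen-bonded peri-naphthol may be sluggish, or methylation at nitrogen may compete. The fallback accepts methylation at both sites and then removes one N-methyl group; it sets out from naphthol 20 and comes back at target 21. Excess MeI with K2CO3 in acetone at reflux should give (1R,3S)-5-(4,5-dimethoxy-7-methylnaphthalen-1-yl)-6,8-dimethoxy-1,2,2,3-tetramethyl-1,2,3,4-tetrahydroisoquinolin-2-ium iodide F10. Sodium thiophenolate in refluxing 2-butanone then removes one N-methyl group by SN2 attack at the least hindered carbon and gives 21.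

Further compounds
F1 | step 9 | 8-methoxy-3-methylnaphthalen-1-ol | COc1cccc2cc(C)cc(O)c12
F2 | step 9 | 8-methoxy-3-methylnaphthalen-1-yl acetate | COc1cccc2cc(C)cc(OC(C)=O)c12
F3 | step 9 | 5-bromo-8-methoxy-3-methylnaphthalen-1-yl acetate | COc1ccc(Br)c2cc(C)cc(OC(C)=O)c12
F4 | step 9 | 5-bromo-8-methoxy-3-methylnaphthalen-1-ol | COc1ccc(Br)c2cc(C)cc(O)c12
F5 | step 9 | 1-bromo-4,5-dimethoxy-7-methylnaphthalene | COc1ccc(Br)c2cc(C)cc(OC)c12
F6 | step 9 | (4,5-dimethoxy-7-methylnaphthalen-1-yl)boronic acid | COc1ccc(B(O)O)c2cc(C)cc(OC)c12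
F7 | step 6 | N-[(2S)-1-(2-iodo-3,5-dimethoxyphenyl)propan-2-yl]acetamide | C[C@H](NC(C)=O)Cc1cc(OC)cc(OC)c1I
F8 | step 6 | (3S)-5-iodo-6,8-dimethoxy-1,3-dimethyl-3,4-dihydroisoquinoline | COc1cc(OC)c2c(c1I)C[C@H](C)N=C2C
F9 | step 6 | (1R,3S)-5-iodo-6,8-dimethoxy-1,3-dimethyl-1,2,3,4-tetrahydroisoquinoline | COc1cc(OC)c2c(c1I)C[C@H](C)N[C@@H]2C
F10 | step 10 | (1R,3S)-5-(4,5-dimethoxy-7-methylnaphthalen-1-yl)-6,8-dimethoxy-1,2,2,3-tetramethyl-1,2,3,4-tetrahydroisoquinolin-2-ium iodide | COc1cc(OC)c2c(c1-c1ccc(OC)c3c(OC)cc(C)cc13)C[C@H](C)[N+](C)(C)[C@@H]2C.[I-]
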